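## The problem

The target 29 is a single ten-membered carbocycle (C1–C10) with no ring fusion to lean on. The whole skeletal difficulty is the closure of one medium ring that holds two trisubstituted Z alkenes, C1(Me)=C2 and C7(Me)=C8, in a skipped 1,5-relationship. Three contiguous stereocentres, C3 (free allylic hydroxyl), C4 (isopropyl) and C5 (4-hydroxybenzoate), are all R and stand 3,4-anti, 4,5-syn and 3,5-anti. C4 and C5 are an aldol pair that one auxiliary can set together, and the C5 oxygen can then fix C3 by internal delivery of hydride. One source of absolute configuration is therefore enough if the triad is built in the open chain. The two oxygens must be told apart (acyl on O5, hydrogen on O3), and their 1,3-relationship invites acyl migration under base. The aryl ester, the free phenol and the allylic alcohol are sensitive; the Z alkenes can isomerise through metal π-allyl intermediates or acid, and the 1,5-diene is open to transannular reactions. The feature that makes the key step possible is the C9–C10 bond. It joins the two allylic methylenes of the diene, each by nature an allylic electrophile, so a sulfonyl group on C10 can reverse the polarity of one and the two carbons can be joined by a plain SN2 reaction that touches neither alkene.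

## Retrosynthesis

**29 from 28.** The O–Si bonds at O3 and at the phenol are cut. Both silyl groups fall in one buffered fluoride step, so no differentiation of O3 and O5 is needed on the ring. The forward step must keep the aroyl group on O5.

**28 from 27.** The C10–S bond is cut; the phenylsulfonyl group is only an auxiliary for ring closure. The forward reduction must put hydrogen on C10 without moving or isomerising the C1=C2 alkene. C10 of 27 may be a mixture of epimers, since the stereocentre disappears here.

**27 from 25 (key disconnection).** The C9–C10 bond is cut, which opens the ring to an open-chain bromo sulfone. Cutting C8–C9 or C10–C1 instead would call for alkenyl-metal chemistry on the ring-closing step, and cutting C3–C4 or C4–C5 would tie ring closure to stereocontrol. The C9–C10 cut leaves both alkenes and all three stereocentres finished in 25. The forward step needs α-alkylation of the sulfonyl allyl anion, ring closure ahead of oligomerisation, and an ester and a silyl ether that stay passive towards a carbanion at −78 °C.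

**25 from 19 (through 24, 23 and 20).** The C9–Br and C10–S bonds are traced back to two allylic oxygens that carry different protecting groups, PMB on O10 and a primary TBS on O9. The sulfone is installed first because it is robust; the labile bromide is made last. The forward steps ask only for orthogonal deprotection: oxidative for PMB, mild acid for the primary silyl ether beside a hindered secondary and an aryl silyl ether.

**19 from 16 and 17 (through 18).** After removal of the O3 silyl group, the C3–H bond and the O5–acyl bond are cut together, which is an Evans–Tishchenko reduction of β-hydroxy enone 16 with aldehyde 17. The neighbouring option, anti-reduction to a diol, would leave two secondary hydroxyls to be told apart later and would need an oxidation–reduction detour on the ring. Here one step sets C3 from C5 and places the final aroyl group on O5. The price is that an aryl ester rides through the ring closure. This is accepted because the ester has no α-hydrogen, is electron-rich and hindered, and sits on O5, not next to the carbanion.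

**16 from 10 and 14.** The C2–C3 bond is cut to Weinreb amide 10 and the Z-alkenyl iodide 14, used as its lithium derivative 15. The iodide comes in two steps from 11 through 13, with the C1=C2 geometry fixed by chelation-controlled anti-carbomagnesiation. The benzyl-type ether on O10 avoids silyl migration to the cis alkenyl carbanion.

**10 from 7 and 4 (through 9).** The C4–C5 bond is cut as an auxiliary-controlled syn-aldol between imide 7 (from 5 and 6) and aldehyde 4. This sets both C4 and C5 in one well-understood step. The forward reaction must tolerate a β,γ-unsaturated aldehyde, which it should at low temperature with little free amine.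

**4 from 1 (through 2).** The aldehyde is traced to a terminal alkyne. The Z-enynol 1 already has the C7=C8 geometry, the hydroxyl on C9 and a latent C5 aldehyde. A fragment that reached this stage with both ends as primary alcohols would need a selective protection that cannot be relied on. Silylation and anti-Markovnikov hydration by hydroboration–oxidation are all that is asked.

## Roads not taken

**Alternative 1:** The ring would be cut at C3–C4 and traced to the thirteen-membered bis-allylic ether A2. n-Butyllithium would lithiate the O–CH2 carbon next to C1=C2, and a [2,3]-Wittig shift would join C3 to C4, contract the ring to ten members and give dienol A1 with an isopropenyl group on C4.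
- Merits: the C–C bond, the ring and the C3 and C4 stereocentres arise in one step, and a thirteen-membered ether is easier to close than a ten-membered carbocycle. In stereocentres made per step this road beats the chosen plan.
- Weak points: two allylic O–CH2 sites compete for lithiation, and a [1,2]-shift can intervene. The C3/C4 relationship and its relation to C5 come from a macrocyclic transition state that cannot be predicted with confidence.
- After the contraction: A1 has the oxygens differentiated the wrong way round (O3 free, O5 silylated), so a protecting-group exchange must precede acylation. The isopropenyl group also needs selective hydrogenation beside two ring alkenes.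
- Comparison: the chosen plan sets the triad by open-chain reactions with known models and puts the aroyl group on O5 without any exchange on the ring.

**Alternative 2:** The ring would be cut at C4–C5 and traced to chloro aldehyde A4. CrCl2 (divalent chromium) would turn the allylic chloride into an allylchromium species that adds through its γ-carbon C4 to the C5 aldehyde, giving A3.
- Merits: the reaction tolerates functionality, is stereoconvergent with respect to the chloride geometry, and its usual anti preference (in the crotyl sense) matches the required C4/C5 relationship. A3 has O5 free and O3 silylated, the right differentiation for direct acylation; in this respect it equals the chosen plan, which obtains the same differentiation from the Evans–Tishchenko step.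
- Weak points: the configuration of C4 relative to the existing C3 depends on facial selectivity in a ten-membered transition state. Two of three stereocentres are thus created in the least predictable step. The isopropenyl group must still be hydrogenated selectively, and A4 carries a β,γ-unsaturated aldehyde at the end of a long chain.
- Comparison: the chosen ring closure creates no stereocentre that matters.

**Alternative 3:** The ring would be cut at C8–C9 and traced to iodo diene A6. 9-Borabicyclo[3.3.1]nonane would hydroborate the terminal vinyl group at C9, and Pd(dppf)Cl2 with Cs2CO3 would couple the alkylborane with the C8 alkenyl iodide to give A5, which is the same compound as 28.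
- Merits: no sulfone has to be installed or removed, so this road is shorter by about three steps. In step count it is better than the chosen plan.
- Weak points: ten-membered rings are at the unfavourable end for palladium-mediated macrocyclisation. The borane must select the terminal alkene of a conjugated diene, the aryl ester must survive aqueous base at elevated temperature, and A6 needs both a Z-iodoalkene and a 2-substituted diene.
- Comparison: the chosen plan offers an irreversible SN2 closure by a soft carbanion at −78 °C, a reaction type with direct precedent for ten-membered 1,5-diene rings.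

Key step: step 15

## Route

Remark: 1 is assumed to be purchasable as the pure Z isomer and 17 as such. C10 of 26 and 27 is carried as both epimers because the sulfone is removed in step 16. TBSO = tert-butyldimethylsilyloxy, PMBO = 4-methoxybenzyloxy. Open-chain compounds 16–26 are named as deca-2,8-dienes whose C1 is ring carbon C10 and whose C10 is ring carbon C9.

Step 1
Reactants: 1 (2Z)-3-methylpent-2-en-4-yn-1-ol
Product: 2 tert-butyldimethyl{[(2Z)-3-methylpent-2-en-4-yn-1-yl]oxy}silane
Conditions: TBSCl, imidazole, CH2Cl2, 0 °C to rt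
Reagents that add atoms: tert-butyldimethylsilyl chloride, CC(C)(C)[Si](C)(C)Cl
Why: Standard silylation of a primary allylic alcohol; the Z alkene is bought in and untouched, and this primary silyl ether is later the only one that mild acid removes.

Step 2
Reactants: 2 tert-butyldimethyl{[(2Z)-3-methylpent-2-en-4-yn-1-yl]oxy}silane
Product: 4 (3Z)-5-(tert-butyldimethylsilyloxy)-3-methylpent-3-enal, via dienylborane 3 (not isolated)
Conditions: Cy2BH (from BH3·SMe2, cyclohexene), THF, 0 °C; then 30% H2O2, pH 7 phosphate buffer, 0 °C; used crude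
Reagents that add atoms: hydrogen peroxide, OO
Why: Anti-Markovnikov hydroboration of the terminal alkyne of a conjugated enyne by a hindered dialkylborane, followed by buffered oxidation; the dienol formed is protonated at the α-carbon, which gives the β,γ-unsaturated aldehyde with the Z alkene unchanged.

Step 3
Reactants: 5 (4S)-4-benzyl-1,3-oxazolidin-2-one; 6 3-methylbutanoyl chloride
Product: 7 (4S)-4-benzyl-3-(3-methylbutanoyl)-1,3-oxazolidin-2-one
Conditions: Et3N, DMAP (cat.), CH2Cl2, 0 °C to rt
Reagents that add atoms: none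
Why: N-Acylation of the oxazolidinone by the acid chloride under nucleophilic acyl-transfer catalysis.

Step 4
Reactants: 7 (4S)-4-benzyl-3-(3-methylbutanoyl)-1,3-oxazolidin-2-one; 4 (3Z)-5-(tert-butyldimethylsilyloxy)-3-methylpent-3-enal
Product: 9 (4S)-4-benzyl-3-[(2S,3R,5Z)-7-(tert-butyldimethylsilyloxy)-3-hydroxy-5-methyl-2-(propan-2-yl)hept-5-enoyl]-1,3-oxazolidin-2-one, via boron enolate 8 (not isolated)
Conditions: Bu2BOTf, i-Pr2NEt, CH2Cl2, −78 to 0 °C; then 4, −78 to 0 °C; pH 7 buffer, MeOH, H2O2, 0 °C
Reagents that add atoms: none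
Why: Evans syn-aldol reaction: the Z boron enolate reacts through a closed chair (Zimmerman–Traxler) transition state on the face away from the benzyl group, so the auxiliary sets C4 and C5 together (4,5-syn); low temperature and near absence of free amine protect the β,γ-unsaturated aldehyde.

Step 5
Reactants: 9 (4S)-4-benzyl-3-[(2S,3R,5Z)-7-(tert-butyldimethylsilyloxy)-3-hydroxy-5-methyl-2-(propan-2-yl)hept-5-enoyl]-1,3-oxazolidin-2-one
Product: 10 (2S,3R,5Z)-7-(tert-butyldimethylsilyloxy)-3-hydroxy-N-methoxy-N,5-dimethyl-2-(propan-2-yl)hept-5-enamide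
Conditions: MeNHOMe·HCl, AlMe3, CH2Cl2, −20 to 0 °C
Reagents that add atoms: N,O-dimethylhydroxylamine hydrochloride, CNOC.Cl
Why: Transamination of the aldol imide by an aluminium amide, helped by the free β-hydroxyl, whose aluminium alkoxide delivers the amide to the exocyclic carbonyl; auxiliary 5 is recovered.

Step 6
Reactants: 11 prop-2-yn-1-ol
Product: 13 (2Z)-3-iodo-2-methylprop-2-en-1-ol, via magnesium chelate 12 (not isolated)
Conditions: MeMgBr, CuI (cat.), THF, −10 °C to rt; then I2, −10 °C
Reagents that add atoms: methylmagnesium bromide, C[Mg]Br; iodine, II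
Why: Copper-catalysed anti-carbomagnesiation of the propargylic alkoxide puts methyl on the carbinol-bearing alkyne carbon and magnesium on the terminal carbon inside a five-membered chelate; iodinolysis with retention gives the Z iodide.

Step 7
Reactants: 13 (2Z)-3-iodo-2-methylprop-2-en-1-ol
Product: 14 1-({[(2Z)-3-iodo-2-methylprop-2-en-1-yl]oxy}methyl)-4-methoxybenzene
Conditions: NaH, PMBCl, Bu4NI (cat.), THF/DMF, 0 °C to rt
Reagents that add atoms: 4-methoxybenzyl chloride, COc1ccc(CCl)cc1
Why: Williamson etherification; a benzyl-type ether is chosen because a silyl group cis to the future C–Li bond could migrate from oxygen to carbon.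

Step 8
Reactants: 14 1-({[(2Z)-3-iodo-2-methylprop-2-en-1-yl]oxy}methyl)-4-methoxybenzene; 10 (2S,3R,5Z)-7-(tert-butyldimethylsilyloxy)-3-hydroxy-N-methoxy-N,5-dimethyl-2-(propan-2-yl)hept-5-enamide
Product: 16 (2Z,5S,6R,8Z)-10-TBSO-6-hydroxy-1-PMBO-2,8-dimethyl-5-(propan-2-yl)deca-2,8-dien-4-one, via alkenyllithium 15 (not isolated)
Conditions: 14 (2.5 equiv), t-BuLi (5 equiv), Et2O, −78 °C; then 10, THF, −78 to −40 °C; aq. NH4Cl
Reagents that add atoms: none
Why: Iodine–lithium exchange keeps the alkene geometry, and the alkenyllithium adds once to the Weinreb amide because the chelated tetrahedral intermediate survives until work-up (Weinreb ketone synthesis); one equivalent of 15 is spent on the C5 hydroxyl.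

Step 9
Reactants: 16 (2Z,5S,6R,8Z)-10-TBSO-6-hydroxy-1-PMBO-2,8-dimethyl-5-(propan-2-yl)deca-2,8-dien-4-one; 17 4-(tert-butyldimethylsilyloxy)benzaldehyde
Product: 18 (2Z,4R,5R,6R,8Z)-10-TBSO-4-hydroxy-1-PMBO-2,8-dimethyl-5-(propan-2-yl)deca-2,8-dien-6-yl 4-(tert-butyldimethylsilyloxy)benzoate
Conditions: SmI2 (0.3 equiv, premixed with 17), 17 (5 equiv), THF, −10 °C
Reagents that add atoms: none
Why: Evans–Tishchenko reduction: divalent samarium is oxidised by the aldehyde to the trivalent samarium alkoxide that catalyses the reaction; the C5 hydroxyl adds to 17 and the hemiacetal passes its hydride to the C3 ketone through a six-membered chair. The C5 oxygen therefore sets the new C3 carbinol anti to itself and leaves the aroyl group on O5.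

Step 10
Reactants: 18 (2Z,4R,5R,6R,8Z)-10-TBSO-4-hydroxy-1-PMBO-2,8-dimethyl-5-(propan-2-yl)deca-2,8-dien-6-yl 4-(tert-butyldimethylsilyloxy)benzoate
Product: 19 (2Z,4R,5S,6R,8Z)-4,10-bis-TBSO-1-PMBO-2,8-dimethyl-5-(propan-2-yl)deca-2,8-dien-6-yl 4-(tert-butyldimethylsilyloxy)benzoate
Conditions: TBSOTf, 2,6-lutidine, CH2Cl2, −78 °C
Reagents that add atoms: tert-butyldimethylsilyl trifluoromethanesulfonate, CC(C)(C)[Si](C)(C)OS(=O)(=O)C(F)(F)F
Why: Silylation of the hindered secondary allylic alcohol by the silyl triflate at low temperature, before the aroyl group can migrate from O5 to O3.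

Step 11
Reactants: 19 (2Z,4R,5S,6R,8Z)-4,10-bis-TBSO-1-PMBO-2,8-dimethyl-5-(propan-2-yl)deca-2,8-dien-6-yl 4-(tert-butyldimethylsilyloxy)benzoate
Product: 20 (2Z,4R,5S,6R,8Z)-4,10-bis-TBSO-1-hydroxy-2,8-dimethyl-5-(propan-2-yl)deca-2,8-dien-6-yl 4-(tert-butyldimethylsilyloxy)benzoate
Conditions: DDQ, CH2Cl2/pH 7 buffer, 0 °C
Reagents that add atoms: none
Why: Oxidative cleavage of the 4-methoxybenzyl ether by benzylic hydride abstraction and hydrolysis; silyl ethers, ester and trisubstituted alkenes are not attacked under buffered conditions.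

Step 12
Reactants: 20 (2Z,4R,5S,6R,8Z)-4,10-bis-TBSO-1-hydroxy-2,8-dimethyl-5-(propan-2-yl)deca-2,8-dien-6-yl 4-(tert-butyldimethylsilyloxy)benzoate
Product: 23 (2Z,4R,5S,6R,8Z)-4,10-bis-TBSO-2,8-dimethyl-1-(phenylsulfonyl)-5-(propan-2-yl)deca-2,8-dien-6-yl 4-(tert-butyldimethylsilyloxy)benzoate, via allylic mesylate 21 (not isolated), via allylic chloride 22 (not isolated)
Conditions: MsCl, 2,4,6-collidine, LiCl, dry DMF, 0 °C; then PhSO2Na, Bu4NI (cat.), rt
Reagents that add atoms: sodium benzenesulfinate, [Na+].[O-]S(=O)c1ccccc1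
Why: Mesylation with in-situ chloride displacement gives the primary allylic chloride without transposition, and the soft sulfinate sulfur then displaces chloride by SN2 under iodide catalysis; the C1=C2 geometry is not involved.

Step 13
Reactants: 23 (2Z,4R,5S,6R,8Z)-4,10-bis-TBSO-2,8-dimethyl-1-(phenylsulfonyl)-5-(propan-2-yl)deca-2,8-dien-6-yl 4-(tert-butyldimethylsilyloxy)benzoate
Product: 24 (2Z,4R,5S,6R,8Z)-4-TBSO-10-hydroxy-2,8-dimethyl-1-(phenylsulfonyl)-5-(propan-2-yl)deca-2,8-dien-6-yl 4-(tert-butyldimethylsilyloxy)benzoate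
Conditions: CSA (cat.), MeOH/CH2Cl2, 0 °C
Reagents that add atoms: none
Why: Acid-catalysed methanolysis removes the unhindered primary silyl ether much faster than the hindered secondary one at C3 or the acid-stable aryl silyl ether.

Step 14
Reactants: 24 (2Z,4R,5S,6R,8Z)-4-TBSO-10-hydroxy-2,8-dimethyl-1-(phenylsulfonyl)-5-(propan-2-yl)deca-2,8-dien-6-yl 4-(tert-butyldimethylsilyloxy)benzoate
Product: 25 (2Z,4R,5S,6R,8Z)-10-bromo-4-TBSO-2,8-dimethyl-1-(phenylsulfonyl)-5-(propan-2-yl)deca-2,8-dien-6-yl 4-(tert-butyldimethylsilyloxy)benzoate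
Conditions: CBr4, PPh3, 2,6-lutidine, CH2Cl2, −20 to 0 °C; used at once
Reagents that add atoms: carbon tetrabromide, BrC(Br)(Br)Br
Why: Appel reaction: bromide displaces the alkoxyphosphonium group at the primary allylic carbon by SN2 under neutral conditions, so the C7=C8 geometry and the sulfone are untouched.

Step 15
Reactants: 25 (2Z,4R,5S,6R,8Z)-10-bromo-4-TBSO-2,8-dimethyl-1-(phenylsulfonyl)-5-(propan-2-yl)deca-2,8-dien-6-yl 4-(tert-butyldimethylsilyloxy)benzoate
Product: 27 (1R,3Z,7Z,9R,10S)-9-TBSO-3,7-dimethyl-6-(phenylsulfonyl)-10-(propan-2-yl)cyclodeca-3,7-dien-1-yl 4-(tert-butyldimethylsilyloxy)benzoate (both epimers at the sulfonyl carbon), via potassium sulfonyl carbanion 26 (not isolated)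
Conditions: KN(SiMe3)2 (1.3 equiv), THF, −78 °C, slow addition of 25 to a final 0.002 M; then to −40 °C
Reagents that add atoms: none
Why: KN(SiMe3)2 removes a proton from ring carbon C10, which is activated by the sulfonyl group and the C1=C2 alkene, and carbanion 26 displaces bromide from the primary allylic carbon C9 in an intramolecular SN2 reaction that forms C9–C10. The closest known reaction type is the intramolecular alkylation of allylic sulfone or sulfide carbanions by allylic halides that closes ten- and fourteen-membered 1,5-diene rings of terpenoids. The ten-membered ring closes in the 10-exo-tet mode, with bromide leaving outside the forming ring. The one new stereocentre, C10, is controlled by no element and need not be, because both epimers lose the sulfonyl group in step 16. The step needs α- and not γ-alkylation; the sulfonyl group secures this by holding charge and counter-ion at C10, and γ-attack would have to form an eight-membered ring through the hindered C2. It needs ring closure ahead of oligomerisation, which slow addition at high dilution and the turns imposed by two Z alkenes and the substituted C3–C5 segment support. Both Z alkenes should persist because neither partner passes through a metal π-allyl and the bromide reacts by direct displacement at −78 °C. The hindered, electron-rich aryl ester on O5, which has no α-hydrogen, and the poor silyloxide leaving group on C3 should stay out of the reaction at this temperature.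

Step 16
Reactants: 27 (1R,3Z,7Z,9R,10S)-9-TBSO-3,7-dimethyl-6-(phenylsulfonyl)-10-(propan-2-yl)cyclodeca-3,7-dien-1-yl 4-(tert-butyldimethylsilyloxy)benzoate
Product: 28 (1R,3Z,7Z,9R,10S)-9-TBSO-3,7-dimethyl-10-(propan-2-yl)cyclodeca-3,7-dien-1-yl 4-(tert-butyldimethylsilyloxy)benzoate
Conditions: 6% Na/Hg, Na2HPO4, MeOH/THF, −20 °C
Reagents that add atoms: none
Why: Reductive desulfonylation by electron transfer: the C–S bond breaks to an allyl radical and then anion that methanol protonates; the phosphate buffer keeps methoxide away from the ester and the aryl silyl ether, and both C10 epimers converge on one product.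

Step 17
Reactants: 28 (1R,3Z,7Z,9R,10S)-9-TBSO-3,7-dimethyl-10-(propan-2-yl)cyclodeca-3,7-dien-1-yl 4-(tert-butyldimethylsilyloxy)benzoate
Product: 29 (1R,3Z,7Z,9R,10R)-9-hydroxy-3,7-dimethyl-10-(propan-2-yl)cyclodeca-3,7-dien-1-yl 4-hydroxybenzoate
Conditions: Bu4NF, AcOH (1:1), THF, 0 °C to rt
Reagents that add atoms: none
Why: Fluoride-induced desilylation of the aryl and the secondary allylic silyl ether; acetic acid keeps the C3 oxygen and the phenol protonated, so the aroyl group should stay on O5.

## Compound list

1 | (2Z)-3-methylpent-2-en-4-yn-1-ol | C#C/C(C)=C\CO | starting material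
2 | tert-butyldimethyl{[(2Z)-3-methylpent-2-en-4-yn-1-yl]oxy}silane | C#C/C(C)=C\CO[Si](C)(C)C(C)(C)C | intermediate
3 | dicyclohexyl[(1E,3Z)-5-(tert-butyldimethylsilyloxy)-3-methylpenta-1,3-dien-1-yl]borane (not isolated) | C1CCCCC1B(C1CCCCC1)/C=C/C(C)=C\CO[Si](C)(C)C(C)(C)C | intermediate
4 | (3Z)-5-(tert-butyldimethylsilyloxy)-3-methylpent-3-enal | O=CC/C(C)=C\CO[Si](C)(C)C(C)(C)C | intermediate
5 | (4S)-4-benzyl-1,3-oxazolidin-2-one | O=C1N[C@@H](Cc2ccccc2)CO1 | starting material
6 | 3-methylbutanoyl chloride | CC(C)CC(Cl)=O | starting material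
7 | (4S)-4-benzyl-3-(3-methylbutanoyl)-1,3-oxazolidin-2-one | CC(C)CC(=O)N1[C@@H](Cc2ccccc2)COC1=O | intermediate
8 | dibutylboron (Z)-enolate of 7 (not isolated) | CCCCB(CCCC)O/C(=C\C(C)C)N1[C@@H](Cc2ccccc2)COC1=O | intermediate
9 | (4S)-4-benzyl-3-[(2S,3R,5Z)-7-(tert-butyldimethylsilyloxy)-3-hydroxy-5-methyl-2-(propan-2-yl)hept-5-enoyl]-1,3-oxazolidin-2-one | O=C(N1[C@@H](Cc2ccccc2)COC1=O)[C@@H](C(C)C)[C@H](O)C/C(C)=C\CO[Si](C)(C)C(C)(C)C | intermediate
10 | (2S,3R,5Z)-7-(tert-butyldimethylsilyloxy)-3-hydroxy-N-methoxy-N,5-dimethyl-2-(propan-2-yl)hept-5-enamide | CON(C)C(=O)[C@@H](C(C)C)[C@H](O)C/C(C)=C\CO[Si](C)(C)C(C)(C)C | intermediate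
11 | prop-2-yn-1-ol | C#CCO | starting material
12 | 4-methyl-2,5-dihydro-1,2-oxamagnesole, the cyclic (Z)-alkenylmagnesium alkoxide (not isolated) | CC1=C[Mg]OC1 | intermediate
13 | (2Z)-3-iodo-2-methylprop-2-en-1-ol | OC/C(C)=C\I | intermediate
14 | 1-({[(2Z)-3-iodo-2-methylprop-2-en-1-yl]oxy}methyl)-4-methoxybenzene | COc1ccc(COC/C(C)=C\I)cc1 | intermediate
15 | {(1Z)-3-[(4-methoxybenzyl)oxy]-2-methylprop-1-en-1-yl}lithium (not isolated) | COc1ccc(COC/C(C)=C\[Li])cc1 | intermediate
16 | (2Z,5S,6R,8Z)-10-(tert-butyldimethylsilyloxy)-6-hydroxy-1-(4-methoxybenzyloxy)-2,8-dimethyl-5-(propan-2-yl)deca-2,8-dien-4-one | COc1ccc(COC/C(C)=C\C(=O)[C@@H](C(C)C)[C@H](O)C/C(C)=C\CO[Si](C)(C)C(C)(C)C)cc1 | intermediate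
17 | 4-(tert-butyldimethylsilyloxy)benzaldehyde | O=Cc1ccc(O[Si](C)(C)C(C)(C)C)cc1 | starting material
18 | (2Z,4R,5R,6R,8Z)-10-(tert-butyldimethylsilyloxy)-4-hydroxy-1-(4-methoxybenzyloxy)-2,8-dimethyl-5-(propan-2-yl)deca-2,8-dien-6-yl 4-(tert-butyldimethylsilyloxy)benzoate | COc1ccc(COC/C(C)=C\[C@@H](O)[C@@H](C(C)C)[C@H](OC(=O)c2ccc(O[Si](C)(C)C(C)(C)C)cc2)C/C(C)=C\CO[Si](C)(C)C(C)(C)C)cc1 | intermediate
19 | (2Z,4R,5S,6R,8Z)-4,10-bis(tert-butyldimethylsilyloxy)-1-(4-methoxybenzyloxy)-2,8-dimethyl-5-(propan-2-yl)deca-2,8-dien-6-yl 4-(tert-butyldimethylsilyloxy)benzoate | COc1ccc(COC/C(C)=C\[C@@H](O[Si](C)(C)C(C)(C)C)[C@@H](C(C)C)[C@H](OC(=O)c2ccc(O[Si](C)(C)C(C)(C)C)cc2)C/C(C)=C\CO[Si](C)(C)C(C)(C)C)cc1 | intermediate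
20 | (2Z,4R,5S,6R,8Z)-4,10-bis(tert-butyldimethylsilyloxy)-1-hydroxy-2,8-dimethyl-5-(propan-2-yl)deca-2,8-dien-6-yl 4-(tert-butyldimethylsilyloxy)benzoate | OC/C(C)=C\[C@@H](O[Si](C)(C)C(C)(C)C)[C@@H](C(C)C)[C@H](OC(=O)c1ccc(O[Si](C)(C)C(C)(C)C)cc1)C/C(C)=C\CO[Si](C)(C)C(C)(C)C | intermediate
21 | 1-methanesulfonate of 20, the allylic mesylate (not isolated) | CS(=O)(=O)OC/C(C)=C\[C@@H](O[Si](C)(C)C(C)(C)C)[C@@H](C(C)C)[C@H](OC(=O)c1ccc(O[Si](C)(C)C(C)(C)C)cc1)C/C(C)=C\CO[Si](C)(C)C(C)(C)C | intermediate
22 | (2Z,4R,5S,6R,8Z)-4,10-bis(tert-butyldimethylsilyloxy)-1-chloro-2,8-dimethyl-5-(propan-2-yl)deca-2,8-dien-6-yl 4-(tert-butyldimethylsilyloxy)benzoate (not isolated) | ClC/C(C)=C\[C@@H](O[Si](C)(C)C(C)(C)C)[C@@H](C(C)C)[C@H](OC(=O)c1ccc(O[Si](C)(C)C(C)(C)C)cc1)C/C(C)=C\CO[Si](C)(C)C(C)(C)C | intermediate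
23 | (2Z,4R,5S,6R,8Z)-4,10-bis(tert-butyldimethylsilyloxy)-2,8-dimethyl-1-(phenylsulfonyl)-5-(propan-2-yl)deca-2,8-dien-6-yl 4-(tert-butyldimethylsilyloxy)benzoate | O=S(=O)(c1ccccc1)C/C(C)=C\[C@@H](O[Si](C)(C)C(C)(C)C)[C@@H](C(C)C)[C@H](OC(=O)c1ccc(O[Si](C)(C)C(C)(C)C)cc1)C/C(C)=C\CO[Si](C)(C)C(C)(C)C | intermediate
24 | (2Z,4R,5S,6R,8Z)-4-(tert-butyldimethylsilyloxy)-10-hydroxy-2,8-dimethyl-1-(phenylsulfonyl)-5-(propan-2-yl)deca-2,8-dien-6-yl 4-(tert-butyldimethylsilyloxy)benzoate | O=S(=O)(c1ccccc1)C/C(C)=C\[C@@H](O[Si](C)(C)C(C)(C)C)[C@@H](C(C)C)[C@H](OC(=O)c1ccc(O[Si](C)(C)C(C)(C)C)cc1)C/C(C)=C\CO | intermediate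
25 | (2Z,4R,5S,6R,8Z)-10-bromo-4-(tert-butyldimethylsilyloxy)-2,8-dimethyl-1-(phenylsulfonyl)-5-(propan-2-yl)deca-2,8-dien-6-yl 4-(tert-butyldimethylsilyloxy)benzoate | O=S(=O)(c1ccccc1)C/C(C)=C\[C@@H](O[Si](C)(C)C(C)(C)C)[C@@H](C(C)C)[C@H](OC(=O)c1ccc(O[Si](C)(C)C(C)(C)C)cc1)C/C(C)=C\CBr | intermediate
26 | potassium salt of the carbanion of 25 at the sulfonyl-bearing carbon (not isolated) | [K+].O=S(=O)(c1ccccc1)[CH-]/C(C)=C\[C@@H](O[Si](C)(C)C(C)(C)C)[C@@H](C(C)C)[C@H](OC(=O)c1ccc(O[Si](C)(C)C(C)(C)C)cc1)C/C(C)=C\CBr | intermediate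
27 | (1R,3Z,7Z,9R,10S)-9-(tert-butyldimethylsilyloxy)-3,7-dimethyl-6-(phenylsulfonyl)-10-(propan-2-yl)cyclodeca-3,7-dien-1-yl 4-(tert-butyldimethylsilyloxy)benzoate, both epimers at C6 | C/C1=C/[C@@H](O[Si](C)(C)C(C)(C)C)[C@@H](C(C)C)[C@H](OC(=O)c2ccc(O[Si](C)(C)C(C)(C)C)cc2)C/C(C)=C\CC1S(=O)(=O)c2ccccc2 | intermediate
28 | (1R,3Z,7Z,9R,10S)-9-(tert-butyldimethylsilyloxy)-3,7-dimethyl-10-(propan-2-yl)cyclodeca-3,7-dien-1-yl 4-(tert-butyldimethylsilyloxy)benzoate | C/C1=C/[C@@H](O[Si](C)(C)C(C)(C)C)[C@@H](C(C)C)[C@H](OC(=O)c2ccc(O[Si](C)(C)C(C)(C)C)cc2)C/C(C)=C\CC1 | intermediate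
29 | (1R,3Z,7Z,9R,10R)-9-hydroxy-3,7-dimethyl-10-(propan-2-yl)cyclodeca-3,7-dien-1-yl 4-hydroxybenzoate | C/C1=C/[C@@H](O)[C@@H](C(C)C)[C@H](OC(=O)c2ccc(O)cc2)C/C(C)=C\CC1 | target

## Step count and risks

Total: 17 steps. Longest linear sequence: 14 steps (steps 1, 2, 4, 5 and 8–17).

**Step 15 (key step).** Most likely failure: intermolecular alkylation to oligomers, because ten-membered closure is entropically and enthalpically the least favourable. Attack through the γ-carbon C2, or loss of the C3 silyloxy group from the allyl anion on warming, could also compete, because the carbanion is delocalised towards C2. Fallback, with the roles of the two ends exchanged: from 19, acid-catalysed methanolysis as in step 13 would give the C9 alcohol F1. An Appel reaction would give the C9 bromide F2, and sodium benzenesulfinate in DMF the C9 sulfone F3. DDQ would then free O10 to give the C10 alcohol F4, and a second Appel reaction would give the C10 bromide F5. KN(SiMe3)2 under the conditions of step 15 would close the same C9–C10 bond to give the C9-sulfonyl macrocycle F6, and Na/Hg as in step 16 would bring the route back at 28. The carbanion then has the fully substituted C7 as its γ-terminus and no oxygen next to the allyl system.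

**Step 16.** Most likely failure: migration of the C1=C2 double bond or loss of its Z geometry, because the intermediate allyl anion can be protonated at C2 as well as at C10; methanolysis of the ester is a lesser risk. Fallback: from 27, PdCl2(dppp) (cat.) and excess LiBHEt3 in THF at 0 °C would remove the sulfonyl group by hydride transfer to a π-allylpalladium intermediate formed by zerovalent palladium. Hydride is expected at the less hindered terminus C10, and the ring restrains the allyl unit. The aryl ester would be cleaved at the same time, giving the ring alcohol F7. Steglich esterification of F7 with 4-(tert-butyldimethylsilyloxy)benzoic acid (EDC·HCl, DMAP, CH2Cl2) would return the route at 28.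

**Step 9.** Most likely failure: slow hemiacetal formation with the electron-rich aromatic aldehyde, which would let retro-aldol cleavage or migration of the aroyl group to O3 compete. Fallback, with hydride donor and final acyl group decoupled: from 16, the Evans–Tishchenko reduction would be run with acetaldehyde to give the C5 acetate F8. TBSOTf and 2,6-lutidine would give the C3 silyl ether F9, and i-Bu2AlH at −78 °C would remove the acetate to give the C5 alcohol F10. Esterification of F10 with 4-(tert-butyldimethylsilyloxy)benzoic acid (EDC·HCl, DMAP) would return the route at 19.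

**Step 2.** Most likely failure: isomerisation of the β,γ-unsaturated aldehyde into conjugation, or 1,6-elimination of silanol, during oxidative work-up and isolation. Fallback: from 2, the same hydroboration and oxidation would be followed in the same flask by NaBH4, so that the stable homoallylic alcohol F11 is isolated. Dess–Martin periodinane buffered with NaHCO3 would then release 4 in an anhydrous, neutral medium directly before step 4.

**Step 5.** Most likely failure: attack at the ring carbonyl of the auxiliary or retro-aldol cleavage, because the α-isopropyl group slows attack at the exocyclic carbonyl. Fallback: from 9, LiOH/H2O2 in THF/water would cleave the auxiliary at the exocyclic carbonyl to give the β-hydroxy acid F12. Coupling of F12 with MeNHOMe·HCl (EDC·HCl, HOBt, i-Pr2NEt) would return the route at 10.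

## Further compounds

F1 | step 15 | (2Z,4R,5S,6R,8Z)-4-(tert-butyldimethylsilyloxy)-10-hydroxy-1-(4-methoxybenzyloxy)-2,8-dimethyl-5-(propan-2-yl)deca-2,8-dien-6-yl 4-(tert-butyldimethylsilyloxy)benzoate | COc1ccc(COC/C(C)=C\[C@@H](O[Si](C)(C)C(C)(C)C)[C@@H](C(C)C)[C@H](OC(=O)c2ccc(O[Si](C)(C)C(C)(C)C)cc2)C/C(C)=C\CO)cc1
F2 | step 15 | (2Z,4R,5S,6R,8Z)-10-bromo-4-(tert-butyldimethylsilyloxy)-1-(4-methoxybenzyloxy)-2,8-dimethyl-5-(propan-2-yl)deca-2,8-dien-6-yl 4-(tert-butyldimethylsilyloxy)benzoate | COc1ccc(COC/C(C)=C\[C@@H](O[Si](C)(C)C(C)(C)C)[C@@H](C(C)C)[C@H](OC(=O)c2ccc(O[Si](C)(C)C(C)(C)C)cc2)C/C(C)=C\CBr)cc1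
F3 | step 15 | (2Z,4R,5S,6R,8Z)-4-(tert-butyldimethylsilyloxy)-1-(4-methoxybenzyloxy)-2,8-dimethyl-10-(phenylsulfonyl)-5-(propan-2-yl)deca-2,8-dien-6-yl 4-(tert-butyldimethylsilyloxy)benzoate | COc1ccc(COC/C(C)=C\[C@@H](O[Si](C)(C)C(C)(C)C)[C@@H](C(C)C)[C@H](OC(=O)c2ccc(O[Si](C)(C)C(C)(C)C)cc2)C/C(C)=C\CS(=O)(=O)c2ccccc2)cc1
F4 | step 15 | (2Z,4R,5S,6R,8Z)-4-(tert-butyldimethylsilyloxy)-1-hydroxy-2,8-dimethyl-10-(phenylsulfonyl)-5-(propan-2-yl)deca-2,8-dien-6-yl 4-(tert-butyldimethylsilyloxy)benzoate | OC/C(C)=C\[C@@H](O[Si](C)(C)C(C)(C)C)[C@@H](C(C)C)[C@H](OC(=O)c1ccc(O[Si](C)(C)C(C)(C)C)cc1)C/C(C)=C\CS(=O)(=O)c1ccccc1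
F5 | step 15 | (2Z,4R,5S,6R,8Z)-1-bromo-4-(tert-butyldimethylsilyloxy)-2,8-dimethyl-10-(phenylsulfonyl)-5-(propan-2-yl)deca-2,8-dien-6-yl 4-(tert-butyldimethylsilyloxy)benzoate | BrC/C(C)=C\[C@@H](O[Si](C)(C)C(C)(C)C)[C@@H](C(C)C)[C@H](OC(=O)c1ccc(O[Si](C)(C)C(C)(C)C)cc1)C/C(C)=C\CS(=O)(=O)c1ccccc1
F6 | step 15 | (1R,3Z,7Z,9R,10S)-9-(tert-butyldimethylsilyloxy)-3,7-dimethyl-5-(phenylsulfonyl)-10-(propan-2-yl)cyclodeca-3,7-dien-1-yl 4-(tert-butyldimethylsilyloxy)benzoate, both epimers at C5 | C/C1=C/[C@@H](O[Si](C)(C)C(C)(C)C)[C@@H](C(C)C)[C@H](OC(=O)c2ccc(O[Si](C)(C)C(C)(C)C)cc2)C/C(C)=C\C(S(=O)(=O)c2ccccc2)C1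
F7 | step 16 | (1R,3Z,7Z,9R,10S)-9-(tert-butyldimethylsilyloxy)-3,7-dimethyl-10-(propan-2-yl)cyclodeca-3,7-dien-1-ol | C/C1=C/[C@@H](O[Si](C)(C)C(C)(C)C)[C@@H](C(C)C)[C@H](O)C/C(C)=C\CC1
F8 | step 9 | (2Z,4R,5R,6R,8Z)-10-(tert-butyldimethylsilyloxy)-4-hydroxy-1-(4-methoxybenzyloxy)-2,8-dimethyl-5-(propan-2-yl)deca-2,8-dien-6-yl acetate | COc1ccc(COC/C(C)=C\[C@@H](O)[C@@H](C(C)C)[C@H](OC(C)=O)C/C(C)=C\CO[Si](C)(C)C(C)(C)C)cc1
F9 | step 9 | (2Z,4R,5S,6R,8Z)-4,10-bis(tert-butyldimethylsilyloxy)-1-(4-methoxybenzyloxy)-2,8-dimethyl-5-(propan-2-yl)deca-2,8-dien-6-yl acetate | COc1ccc(COC/C(C)=C\[C@@H](O[Si](C)(C)C(C)(C)C)[C@@H](C(C)C)[C@H](OC(C)=O)C/C(C)=C\CO[Si](C)(C)C(C)(C)C)cc1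
F10 | step 9 | (2Z,4R,5S,6R,8Z)-4,10-bis(tert-butyldimethylsilyloxy)-1-(4-methoxybenzyloxy)-2,8-dimethyl-5-(propan-2-yl)deca-2,8-dien-6-ol | COc1ccc(COC/C(C)=C\[C@@H](O[Si](C)(C)C(C)(C)C)[C@@H](C(C)C)[C@H](O)C/C(C)=C\CO[Si](C)(C)C(C)(C)C)cc1
F11 | step 2 | (3Z)-5-(tert-butyldimethylsilyloxy)-3-methylpent-3-en-1-ol | OCC/C(C)=C\CO[Si](C)(C)C(C)(C)C
F12 | step 5 | (2S,3R,5Z)-7-(tert-butyldimethylsilyloxy)-3-hydroxy-5-methyl-2-(propan-2-yl)hept-5-enoic acid | OC(=O)[C@@H](C(C)C)[C@H](O)C/C(C)=C\CO[Si](C)(C)C(C)(C)C
A1 | alternative 1 | ten-membered (Z,Z)-dienol with C3 hydroxyl, C4 isopropenyl and C5 triethylsilyloxy groups | C/C1=C/[C@@H](O)[C@@H](C(C)=C)[C@H](O[Si](CC)(CC)CC)C/C(C)=C\CC1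
A2 | alternative 1 | thirteen-membered bis-allylic ether with O3 bridging C3 and the future isopropenyl methylene, C5 triethylsilyloxy | C/C1=C/COC/C(C)=C/[C@H](O[Si](CC)(CC)CC)C/C(C)=C\CC1
A3 | alternative 2 | ten-membered (Z,Z)-diene with C3 tert-butyldimethylsilyloxy, C4 isopropenyl and free C5 hydroxyl groups | C/C1=C/[C@@H](O[Si](C)(C)C(C)(C)C)[C@@H](C(C)=C)[C@H](O)C/C(C)=C\CC1
A4 | alternative 2 | open-chain C5 aldehyde with C3 tert-butyldimethylsilyloxy group and a terminal allylic chloride whose γ-carbon is C4 | O=CC/C(C)=C\CC/C(C)=C\[C@@H](O[Si](C)(C)C(C)(C)C)/C=C(\C)CCl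
A5 | alternative 3 | bis-silylated target, identical with 28 | C/C1=C/[C@@H](O[Si](C)(C)C(C)(C)C)[C@@H](C(C)C)[C@H](OC(=O)c2ccc(O[Si](C)(C)C(C)(C)C)cc2)C/C(C)=C\CC1
A6 | alternative 3 | open-chain C8 (Z)-alkenyl iodide with a terminal C9=C10 vinyl group on C1, O3 silylated and O5 aroylated | C=C/C(C)=C\[C@@H](O[Si](C)(C)C(C)(C)C)[C@@H](C(C)C)[C@H](OC(=O)c1ccc(O[Si](C)(C)C(C)(C)C)cc1)C/C(C)=C\I
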